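Readings and results are simulated with constants of no real substance; scatter was added.

At 10 h you read how far right-handed substrate leads left-handed substrate among what is left, in two flasks that differ in partner. The one earlier run, delta, stops at 4.00 h.

| flask | left-handed substrate | right-handed substrate | partner | precatalyst | remark | time |
|---|---|---|---|---|---|---|
| delta | 0.050 M | 0.050 M | 0.11 M | 0.67 mM | run made earlier |  |
| ochre | 0.050 M | 0.050 M | 0.110 M | 1.0 mM |  | 10 h |
| violet | 0.050 M | 0.050 M | 0.300 M | 1.0 mM |  | 10 h |

delta run (percent of the left-handed substrate and right-handed substrate together charged)

| time / h | right-handed substrate / % | left-handed substrate / % | left-handed product / % |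
|---|---|---|---|
| 0.667 | 48 | 48 | 0 |
| 1.33 | 52 | 44 | 1 |
| 2.00 | 50 | 41 | 7 |
| 2.50 | 52 | 38 | 11 |
| 3.00 | 53 | 36 | 17 |
| 4.00 | 47 | 35 | 21 |

(readings scatter by 2 percentage points)

- which one finishes higher in excess of right-handed substrate over left-handed substrate among what is left of the two ("neither" within 2 percentage points) (ochre / violet / neither)
- excess of right-handed substrate over left-handed substrate among what is left of the two at the end, ochre
- excess of right-handed substrate over left-handed substrate among what is left of the two at the end, violet

- free catalyst is single-handed; left-handed substrate and right-handed substrate are mirror images of each other, charged as a racemate, each of them at the stated concentration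
- what was read earlier has a scatter of 2 percentage points, one standard deviation
- an excess is below zero if the other one leads
- no earlier run changes the charge of precatalyst; that part of a forecast is a guess

Delta's last reading looks impossible. It shows 21% of left-handed product, yet left-handed substrate, which began at 0.5 of the charge, has lost 15 percentage points. Each reading carries 2 points, but I take the difference as real: right-handed substrate seems to turn into left-handed substrate (racemisation) and refill it.

So follow the gap g, right-handed minus left-handed substrate. I take it that left-handed product widens g one for one, and that the turning-over narrows it in proportion to g. Delta's gaps average ḡ, and what has closed by the last reading is product minus gap: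

ḡ = 10 points

κ = 0.225 h⁻¹

I call κ the closing rate, the share of the gap closed per hour. It is loose, given the scatter, and it means a gap half-life of 3.08 h.

If product grows at a mean pace p over a time t, and the mean gap is taken as the final gap G, then:

G = p/(κ + 1/t)

If the gap ends above its mean, that overstates the closing, so G errs low. For ochre I keep delta's mean pace, guessing that the extra catalyst and the sag cancel:

p = 0.0525 h⁻¹, product P = 52.5%, G = 16.2%

excess = G/(1 − P) = 34.0%

No run varies partner, so for violet I can only guess that more partner speeds the product and that the excess ends higher, without a number.

The forecast said violet, with 62% for ochre and 85% for violet: “so selectivity is high”.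

Ochre ends at 30.3% and violet at 59.6%, so violet finishes higher.

    left-handed substrate ⇌ right-handed substrate (k = 0.0824 h⁻¹)
    partner + free catalyst + left-handed substrate → free catalyst + left-handed product (k = 8750 M⁻² h⁻¹)
    partner + free catalyst + right-handed substrate → free catalyst + right-handed product (k = 241 M⁻² h⁻¹)
    partner + precatalyst → free catalyst + spent reagent (k = 1.76 M⁻¹ h⁻¹)
    free catalyst → spent catalyst B (k = 0.267 h⁻¹)
    partner + free catalyst → spent catalyst A (k = 0.374 M⁻¹ h⁻¹)

At 10.0 h ochre holds 35.9% right-handed against 19.2% left-handed substrate, a gap of 17 points. Ochre's own pace, left-handed less right-handed product over the time, gives G = 12.7%, lower than that gap. With the gap steady, G would be pace over κ, and ochre's mean pace from there on gives 2.98%. The same flask read at 25.0 h shows a gap of 4 points.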